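The numbers in the tables are calculated with made-up constants; noise was put on by code.

Count the first end groups. The flasks, the readings and the question are these.

| flask | first end groups | second end groups | remark | time |
|---|---|---|---|---|
| Monday's | 0.10 M | 0.11 M | run made earlier |  |
| Sunday's | 0.10 M | 0.76 M | run made earlier |  |
| autumn | 0.10 M | 0.100 M |  | 40 min |
| spring | 0.10 M | 0.150 M |  | 40 min |
| winter | 0.10 M | 0.250 M |  | 40 min |
| dusk | 0.10 M | 0.300 M |  | 40 min |
| noon | 0.10 M | 0.500 M |  | 40 min |

| run | time / min | links / % | first end groups / % |
|---|---|---|---|
| Monday's | 5.00 | 15 | 5 |
| Monday's | 10.0 | 21 | 8 |
| Monday's | 15.0 | 20 | 5 |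
| Monday's | 20.0 | 20 | 5 |
| Sunday's | 1.50 | 49 | 9 |
| Sunday's | 4.00 | 56 | 5 |
| Sunday's | 8.00 | 57 | 2 |
| Sunday's | 20.0 | 62 | 3 |

(each reading ± 1.5 percentage points)

- percent here means first end groups units held: one homo dimer counts as two
- candidate steps: first end groups + second end groups <-> links + released group; 2 first end groups -> homo dimer; first end groups <-> dormant form
- "hardly changes" means that all values lie within two and a half points (for a concentration: within two and a half percent of the largest)

- amount of links at the end, in percent of the first end groups charged for autumn, spring, winter, dusk, noon, in this order
- the shape of the row from first to last (falls, then rises / rises all the way / falls all the way / hardly changes / rises, then falls)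

I split the charge of first end groups into a free share, a share in links, and a remainder I call the parked share, homo dimer and dormant form together. The parked share is 75.0% in Monday's run at 20.0 min and 35.0% in Sunday's run at 20.0 min. Dividing links by parked share and then by the second end groups charged gives 2.42 M⁻¹ for Monday's run and 2.33 M⁻¹ for Sunday's run, although their charges stand a factor of 6.91 apart. So I carry the mean of these readings, 2.38 M⁻¹, as a selectivity factor, the links won per parked share and per molar of second end groups.

Taking the free share as the mean of those last readings, 4.00%, the balance gives links of 18.4% for autumn and 52.1% for noon.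

One link I can rework from these readings is dividing by the charge, since one second end group goes into each link, while the readings themselves stop at 20.0 min and the question stands at 40 min. I reforge it with the charge less half of what the links took, which turns the factor into 2.55 M⁻¹, and I commit to 18.0% for autumn and 52.5% for noon.

The forecast gives 19%, 25%, 34%, 38% and 49%, a row that rises all the way, on the ground that “Kinetic competition fits better”. My autumn lies below its first value, and my noon lies above its last.

The flasks give 24.7%, 31.2%, 40.2%, 43.6% and 53.4%, a row that rises all the way.

    first end groups + second end groups ⇌ links + released group (K = 2.00, k = 1.40 M⁻¹ min⁻¹)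
    2 first end groups → homo dimer (k = 1.30 M⁻¹ min⁻¹)
    first end groups ⇌ dormant form (K = 10.0, k = 0.640 min⁻¹)

Autumn stands 6.7 percentage points above my figure. In autumn the dormant form still holds 53.1% at 40.0 min, down from 57.7% at 20.0 min, while links go from 21.2% to 24.7%. The selectivity factor reckoned from autumn's end comes to 3.52 M⁻¹, more than the 2.38 M⁻¹ I carried, and the same reckoning for noon gives 2.46 M⁻¹.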